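**Retrosynthetic overview**

1. Numbering, used for every intermediate: C1 tertiary carbinol, C2–C4 crotonoyl, C5 ester carbon, C6/C7 lactone O–CH and CH, C8, C9 (CHOH), C10 (CHCH3), C11 (on C7), C12 (carboxyl), C13 (=CH2). The strategy rests on the cycloheptane C1–C5–C6–C7–C8–C9–C10: the C7 branch, the C9 oxygen and the C10 methyl surround C1 as the isopropenyl carbon, C3 and the methyl-bearing C2 surround the carbonyl of carvone, with one extra ring carbon (C5) between C1 and C6.
2. Late disconnections: the C5 ester by back-side opening of a C1–C5 oxirane with 3-methylbutanoic acid; the oxirane from the C1 hydroxyl and a C5 iodide; the γ-lactone (C6–O) and the C5 iodide together by iodolactonization of C5=C6 with the C7 acrylic acid (oxidised isopropenyl group); the crotonoyl group by aldol condensation of a C1 acetyl group installed by acetyl-anion addition to the C1 ketone.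
3. Key disconnection: the cyclohept-2-enone (C1=O, C5=C6) goes back to a 1-trimethylsiloxybicyclo[4.1.0]heptane that is opened oxidatively at the shared C1–C6 bond, so that the cyclopropane methylene becomes C5.
4. The siloxycyclopropane comes from a carvone-derived cyclohexanone with C9–OSi and C10–CH3 trans. This pair is set by syn hydroboration of the carvone ring alkene inside a temporary iodoether that masks the isopropenyl group and the C1 oxygen.
5. Ring order: the carbocycle of (R)-carvone is enlarged from six to seven members (step 9), then the γ-lactone is closed (step 15); the oxirane of steps 16–17 is transient.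

Key step: step 9

Remark on the chemistry: α is the ring face that carries the C7 side chain, β the other face (target: C10–CH3, C1–OH, C6–O α; C9–OH, C5–O, C1 acyl β); the C10 methyl, trans to the C9 oxygen and cis to the C7 branch, is not expected from protonation or equilibration of a C10 enolate, so it is set by a mechanistically enforced syn addition and kept away from enolising conditions until C1 is no longer a carbonyl carbon.

**Route**

Step 1
Reactants: 1 (R)-(−)-carvone
Product: 2 (1R,5R)-cis-carveol (C1 hydroxyl α, cis to the isopropenyl group)
Conditions: NaBH4, CeCl3·7H2O, MeOH, 0 °C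
Reagents that add atoms: none
Why: Luche reduction delivers hydride to the carbonyl carbon only and from the axial direction, so the new C1 hydroxyl is equatorial and cis to the isopropenyl group at C7, the relationship that the ether bridge of step 2 needs.

Step 2
Reactants: 2 cis-carveol
Product: 3 iodoether 7-(iodomethyl)-4,7-dimethyl-6-oxabicyclo[3.2.1]oct-3-ene (C1–O–C11 bridge on the α face, C11 epimers)
Conditions: I2, NaHCO3, MeCN, 0 °C to rt, dark
Reagents that add atoms: iodine (II)
Why: Iodoetherification, in which the reversibly formed iodonium ion of the isopropenyl group is trapped by the cis C1 hydroxyl in a 5-exo Markovnikov closure while the ring alkene has no nucleophile within reach, masks the isopropenyl group and the C1 oxygen in one operation and lays a two-atom bridge under the α face of C9=C10.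

Step 3
Reactants: 3 iodoether
Product: 5 bicyclic alcohol (C9 hydroxyl β, C10 hydrogen β, C10 methyl α), via C9 alkylborane 4 (not isolated)
Conditions: BH3·THF, THF, 0 °C to rt; then NaOH, H2O2, 0 °C
Reagents that add atoms: hydrogen peroxide (OO)
Why: Hydroboration–oxidation places boron on the less substituted C9, remote from the allylic oxygen, and adds B and H syn from the β face because the O–C11 bridge lies 1,3-diaxial over the α face of C9, so that the C9 oxygen ends β and the C10 methyl α (trans to the C9 oxygen, cis to the C7 branch), the oxidation going with retention.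

Step 4
Reactants: 5 bicyclic alcohol
Product: 6 tert-butyldimethylsilyl ether of 5
Conditions: TBSOTf, 2,6-lutidine, CH2Cl2, −78 to 0 °C
Reagents that add atoms: tert-butyldimethylsilyl triflate (CC(C)(C)[Si](C)(C)OS(=O)(=O)C(F)(F)F)
Why: Silylation of the hindered secondary alcohol with the reactive silyl triflate and a non-nucleophilic base leaves the tertiary ether and the neopentyl-type iodide untouched.

Step 5
Reactants: 6 silyl ether
Product: 7 cyclohexanol (C1–OH α, C10–CH3 α, C9–OSi β, C7 isopropenyl α)
Conditions: Zn dust, NH4Cl, EtOH, 75 °C
Reagents that add atoms: none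
Why: Zinc inserts into the primary C–I bond and the β-alkoxy organozinc fragments (Boord-type reductive elimination), which regenerates the isopropenyl group regiospecifically and frees the C1 alcohol under neutral conditions that the silyl ether tolerates.

Step 6
Reactants: 7 cyclohexanol
Product: 8 (2S,3R,5R)-3-[(tert-butyldimethylsilyl)oxy]-2-methyl-5-(prop-1-en-2-yl)cyclohexan-1-one
Conditions: Dess–Martin periodinane, pyridine, CH2Cl2, 0 °C to rt
Reagents that add atoms: none
Why: Dess–Martin oxidation in a buffered, non-enolising medium gives the ketone without epimerising C10, which now lies α to the carbonyl group in its kinetically set, less stable configuration.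

Step 7
Reactants: 8 cyclohexanone
Product: 9 C1=C6 trimethylsilyl enol ether
Conditions: LiN(iPr)2, Me3SiCl, THF, −78 °C (ketone added to the base/silyl chloride mixture); Et3N, pentane work-up
Reagents that add atoms: chlorotrimethylsilane (C[Si](C)(C)Cl)
Why: Kinetic deprotonation by the hindered amide at the C6 methylene and not at the C10 methine, which is flanked by the methyl and silyloxy groups, with trapping in situ gives the less substituted enol ether, so that C10 is never enolised and the carbon to be inserted will stand on the C6 side.

Step 8
Reactants: 9 enol ether, 10 diiodomethane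
Product: 11 1-trimethylsiloxybicyclo[4.1.0]heptane (methylene on C1 and C6, C7 isopropenyl α, C9–OSi β, C10–CH3 α)
Conditions: Et2Zn, CH2I2, CH2Cl2, 0 °C; pyridine quench
Reagents that add atoms: diiodomethane 10 (ICI)
Why: The Furukawa variant of the Simmons–Smith cyclopropanation is much faster on the electron-rich enol ether than on the 1,1-disubstituted isopropenyl alkene, and the face of addition (expected anti to the C7 and C10 substituents) is of no consequence because both new stereocentres disappear in step 9.

Step 9
Reactants: 11 siloxycyclopropane
Product: 13 cyclohept-2-enone (C1=O, C5=C6, C7 isopropenyl α, C9–OSi β, C10–CH3 α), via 3-chlorocycloheptanone 12 (not isolated)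
Conditions: FeCl3 (anhydrous), pyridine, DMF, 0 °C; then NaOAc, MeOH, 50 °C
Reagents that add atoms: none
Why: FeCl3 takes one electron from the siloxycyclopropane, and the oxygen-centred radical cation opens the strained C1–C6 bond common to both rings, which turns C1 into the carbonyl carbon (the silyl group leaves as Me3SiCl) and leaves a secondary radical at C6 that is now separated from C1 by the former cyclopropane methylene, C5. A second FeCl3 transfers a chlorine atom to C6 to give the 3-chlorocycloheptanone 12, and NaOAc then removes HCl through the C5 enolate (E1cB) to give the C5=C6 enone; the closest known reaction is the Saegusa–Ito FeCl3 ring enlargement of 1-siloxybicyclo[n.1.0]alkanes to cycloalk-2-enones. The seven-membered ring is not closed but arises by ring expansion, through fragmentation of the zero-atom bridge of the bicyclo[4.1.0]heptane, and no C–C bond is formed. No stereocentre is created, since the C6 chloride is lost again, while C7, C9 and C10 are not involved. The step needs cleavage of the internal and not of an external cyclopropane bond, which the substrate secures because only this path gives a secondary radical and relieves the ring fusion, and it needs the new carbon on the C6 side, which was fixed by the kinetic enol ether of step 7. The isopropenyl group and the silyl ether should survive FeCl3 in DMF at 0 °C, and acetate is chosen as a base too weak to enolise the hindered C10 position or to expel the C9 silyloxy group.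

Step 10
Reactants: 13 cycloheptenone, 14 ethyl vinyl ether
Product: 16 acetyl carbinol (C1 hydroxyl α, acetyl β), via 1-ethoxyvinyl carbinol 15 (not isolated)
Conditions: 14, tBuLi, THF, −78 to 0 °C; then 13, −78 °C; then 0.5 M HCl, THF, 0 °C
Reagents that add atoms: ethyl vinyl ether 14 (C=COCC); water (O)
Why: 1-Ethoxyvinyllithium, an acetyl anion equivalent, adds 1,2 to the enone carbonyl as a hard, branched nucleophile from the β face, opposite to the adjacent C10 methyl group, which sets C1 with its oxygen α, and brief aqueous acid hydrolyses the enol ether to the methyl ketone without ionising the tertiary allylic alcohol.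

Step 11
Reactants: 16 acetyl carbinol, 17 acetaldehyde
Product: 18 aldol (3-hydroxybutanoyl carbinol, C4 epimers)
Conditions: LiN(iPr)2 (2.2 equiv), THF, −78 °C; then 17; AcOH quench at −78 °C
Reagents that add atoms: acetaldehyde 17 (CC=O)
Why: The alkoxide–enolate dianion, in which the acetyl methyl is the only enolisable position because C1 is quaternary, undergoes a kinetic aldol addition to acetaldehyde, and the new carbinol centre at C4 is removed in step 12.

Step 12
Reactants: 18 aldol
Product: 20 (E)-crotonoyl carbinol, via acetate 19 (not isolated)
Conditions: Ac2O, DMAP, pyridine, CH2Cl2, 0 °C; then DBU, 0 °C to rt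
Reagents that add atoms: none
Why: The secondary alcohol is acetylated much faster than the tertiary C1 hydroxyl, and E1cB loss of acetate from the β-acetoxy ketone gives the thermodynamically favoured (E)-enone.

Step 13
Reactants: 20 crotonoyl carbinol
Product: 21 allylic alcohol (C12–OH)
Conditions: SeO2 (0.5 equiv), tBuOOH, CH2Cl2, rt
Reagents that add atoms: selenium dioxide (O=[Se]=O); tert-butyl hydroperoxide (CC(C)(C)OO)
Why: Allylic oxidation with SeO2 (ene reaction followed by a [2,3]-sigmatropic shift) takes the methyl group of the electron-rich 1,1-disubstituted alkene in preference to the methine hydrogen at C7, which is the only allylic hydrogen of C5=C6, and to the methyl group of the electron-poor enone.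

Step 14
Reactants: 21 allylic alcohol
Product: 23 acrylic acid (C12 carboxyl), via enal 22 (not isolated)
Conditions: Dess–Martin periodinane, pyridine, CH2Cl2, 0 °C; then NaClO2, NaH2PO4, 2-methyl-2-butene, tBuOH/H2O, 0 °C to rt
Reagents that add atoms: sodium chlorite ([Na+].[O-]Cl=O)
Why: Dess–Martin oxidation of the only primary alcohol and Pinnick oxidation of the resulting 2-substituted acrolein give the acrylic acid, the added alkene scavenging hypochlorite so that the alkenes, the enone and the tertiary alcohol are left alone.

Step 15
Reactants: 23 acrylic acid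
Product: 24 iodolactone (cis-fused α-methylene γ-lactone, C6–O α, C5–I β)
Conditions: I2, NaHCO3, MeCN/H2O, 0 °C to rt, dark
Reagents that add atoms: iodine (II)
Why: Iodolactonization, in which the carboxylate held on the α face of C7 opens the β-iodonium ion of C5=C6 at C6 in a 5-exo anti addition, gives the cis-fused γ-lactone with the C6 oxygen α and the C5 iodide β, the electron-poor acrylate and enone double bonds being inert to iodine.

Step 16
Reactants: 24 iodolactone
Product: 25 α,β-epoxy ketone (C1–C5 oxirane, oxygen α)
Conditions: K2CO3, MeCN, 0 °C to rt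
Reagents that add atoms: none
Why: The alkoxide of the C1 hydroxyl, which stands anti to the C5 iodide, displaces it from the back side (halohydrin to oxirane closure, SN2), which inverts C5 and gives the α,β-epoxy ketone with its oxygen on the α face, and only the desired C1 epimer can undergo this closure.

Step 17
Reactants: 25 epoxy ketone, 26 3-methylbutanoic acid
Product: 27 C9 silyl ether of the target (C5 isovalerate β, C1 hydroxyl α)
Conditions: 26 (solvent), cesium 3-methylbutanoate (0.5 equiv), 60 °C
Reagents that add atoms: 3-methylbutanoic acid 26 (CC(C)CC(O)=O)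
Why: Acidolysis of the α,β-epoxy ketone takes place at the β-carbon C5 with inversion, since C1 is fully substituted and deactivated by the adjacent carbonyl group, so that this second inversion places the ester oxygen on the β face, trans to both the C1 hydroxyl and the lactone oxygen, and installs the isovalerate without a free C5 hydroxyl that could add to the enone.

Step 18
Reactants: 27 silyl ether
Product: 28 target CNP0186412.1
Conditions: HF·pyridine, pyridine, THF, 0 °C to rt
Reagents that add atoms: none
Why: Buffered fluoride cleaves the secondary silyl ether while the α-methylene lactone, the ester, the enone and the α-ketol are stable to these mildly acidic, non-nucleophilic conditions.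

**Compound list**

1 | (R)-(−)-carvone | CC1=CC[C@H](CC1=O)C(C)=C | starting material
2 | (1R,5R)-cis-carveol | O[C@@H]1C[C@H](C(C)=C)CC=C1C | intermediate
3 | 7-(iodomethyl)-4,7-dimethyl-6-oxabicyclo[3.2.1]oct-3-ene (C11 epimers) | CC1=CC[C@@H]2C[C@H]1OC2(C)CI | intermediate
4 | C9 alkylborane of 3 (drawn as the monoalkylborane, boron β) | C[C@H]1[C@H](B)C[C@@H]2C[C@H]1OC2(C)CI | intermediate (not isolated)
5 | 7-(iodomethyl)-4,7-dimethyl-6-oxabicyclo[3.2.1]octan-3-ol (C9–OH β, C10–CH3 α) | C[C@H]1[C@H](O)C[C@@H]2C[C@H]1OC2(C)CI | intermediate
6 | tert-butyldimethylsilyl ether of 5 | C[C@H]1[C@H](O[Si](C)(C)C(C)(C)C)C[C@@H]2C[C@H]1OC2(C)CI | intermediate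
7 | 3-[(tert-butyldimethylsilyl)oxy]-2-methyl-5-(prop-1-en-2-yl)cyclohexan-1-ol (C1–OH α, C10–CH3 α, C9–OSi β, isopropenyl α) | C[C@H]1[C@H](O[Si](C)(C)C(C)(C)C)C[C@@H](C(C)=C)C[C@H]1O | intermediate
8 | (2S,3R,5R)-3-[(tert-butyldimethylsilyl)oxy]-2-methyl-5-(prop-1-en-2-yl)cyclohexan-1-one | O=C1C[C@H](C(C)=C)C[C@@H](O[Si](C)(C)C(C)(C)C)[C@@H]1C | intermediate
9 | C1=C6 trimethylsilyl enol ether of 8 | C[Si](C)(C)OC1=C[C@H](C(C)=C)C[C@@H](O[Si](C)(C)C(C)(C)C)[C@@H]1C | intermediate
10 | diiodomethane | ICI | starting material
11 | 1-trimethylsiloxybicyclo[4.1.0]heptane with isopropenyl, silyl ether and methyl groups | C[Si](C)(C)O[C@]12C[C@H]1[C@H](C(C)=C)C[C@@H](O[Si](C)(C)C(C)(C)C)[C@@H]2C | intermediate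
12 | 3-chlorocycloheptanone (C6–Cl, either configuration) | O=C1CC(Cl)[C@H](C(C)=C)C[C@@H](O[Si](C)(C)C(C)(C)C)[C@@H]1C | intermediate (not isolated)
13 | cyclohept-2-enone (C5=C6) with C7 isopropenyl, C9 silyl ether and C10 methyl | O=C1C=C[C@H](C(C)=C)C[C@@H](O[Si](C)(C)C(C)(C)C)[C@@H]1C | intermediate
14 | ethyl vinyl ether | C=COCC | starting material
15 | 1-(1-ethoxyvinyl) carbinol (C1–OH α) | CCOC(=C)[C@@]1(O)C=C[C@H](C(C)=C)C[C@@H](O[Si](C)(C)C(C)(C)C)[C@@H]1C | intermediate (not isolated)
16 | 1-acetyl carbinol (C1–OH α, acetyl β) | CC(=O)[C@@]1(O)C=C[C@H](C(C)=C)C[C@@H](O[Si](C)(C)C(C)(C)C)[C@@H]1C | intermediate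
17 | acetaldehyde | CC=O | starting material
18 | 1-(3-hydroxybutanoyl) carbinol (C4 epimers) | CC(O)CC(=O)[C@@]1(O)C=C[C@H](C(C)=C)C[C@@H](O[Si](C)(C)C(C)(C)C)[C@@H]1C | intermediate
19 | 1-(3-acetoxybutanoyl) carbinol (C4 epimers) | CC(OC(C)=O)CC(=O)[C@@]1(O)C=C[C@H](C(C)=C)C[C@@H](O[Si](C)(C)C(C)(C)C)[C@@H]1C | intermediate (not isolated)
20 | 1-[(E)-but-2-enoyl] carbinol | C/C=C/C(=O)[C@@]1(O)C=C[C@H](C(C)=C)C[C@@H](O[Si](C)(C)C(C)(C)C)[C@@H]1C | intermediate
21 | allylic alcohol (C7 3-hydroxyprop-1-en-2-yl) | C/C=C/C(=O)[C@@]1(O)C=C[C@H](C(=C)CO)C[C@@H](O[Si](C)(C)C(C)(C)C)[C@@H]1C | intermediate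
22 | enal (C7 3-oxoprop-1-en-2-yl) | C/C=C/C(=O)[C@@]1(O)C=C[C@H](C(=C)C=O)C[C@@H](O[Si](C)(C)C(C)(C)C)[C@@H]1C | intermediate (not isolated)
23 | acrylic acid (C7 1-carboxyvinyl) | C/C=C/C(=O)[C@@]1(O)C=C[C@H](C(=C)C(O)=O)C[C@@H](O[Si](C)(C)C(C)(C)C)[C@@H]1C | intermediate
24 | iodolactone (C6–O α, C5–I β, C1–OH α) | C=C1C(=O)O[C@@H]2[C@H]1C[C@@H](O[Si](C)(C)C(C)(C)C)[C@H](C)[C@@](O)(C(=O)/C=C/C)[C@H]2I | intermediate
25 | α,β-epoxy ketone (C1–C5 oxirane, oxygen α) | C=C1C(=O)O[C@@H]2[C@H]1C[C@@H](O[Si](C)(C)C(C)(C)C)[C@H](C)[C@]3(C(=O)/C=C/C)O[C@H]23 | intermediate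
26 | 3-methylbutanoic acid (isovaleric acid) | CC(C)CC(O)=O | starting material
27 | C9 tert-butyldimethylsilyl ether of the target | C=C1C(=O)O[C@@H]2[C@H]1C[C@@H](O[Si](C)(C)C(C)(C)C)[C@H](C)[C@@](O)(C(=O)/C=C/C)[C@H]2OC(=O)CC(C)C | intermediate
28 | CNP0186412.1 | C=C1C(=O)O[C@@H]2[C@H]1C[C@@H](O)[C@H](C)[C@@](O)(C(=O)/C=C/C)[C@H]2OC(=O)CC(C)C | target

**Step count**

Total: 18 steps. Longest linear sequence: 18 steps from (R)-carvone.

**Steps most likely to fail**

Step 9 (key step). The loss of HCl passes through enolates. Enolisation on the C10 side would scramble the kinetically set methyl centre or expel the C9 silyloxy group, vinylogous enolisation would touch C7, and HCl from the FeCl3 stage may cleave the silyl ether. The fallback sets out from ketone 8 and needs no base. Lewis-acid-promoted one-carbon homologation with trimethylsilyldiazomethane (Me3SiCHN2, BF3·OEt2, CH2Cl2, −78 °C), in which the less substituted C6 migrates, should give the 2-(trimethylsilyl)cycloheptanone F1. On warming, the 1,3 shift of silicon from carbon to oxygen should give the C1=C5 trimethylsilyl enol ether F2, with the double bond fixed at the inserted carbon. Saegusa–Ito dehydrogenation with Pd(OAc)2 in MeCN then comes back to the route at 13.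

Step 10. The organolithium may approach the C1 carbonyl group from the α face (wrong C1 epimer) or act as a base. A wrong C1 epimer would show itself at step 16, where a cis iodohydrin cannot close. The fallback sets out from 13 and changes both the nucleophile class and the way the acetyl group is made. A slim sp nucleophile (HC≡CMgBr, THF, 0 °C), whose approach to ring ketones follows torsional rather than steric control and is typically complementary to that of branched reagents, should give the 1-ethynyl carbinol F3. Markovnikov hydration of the terminal alkyne (Ph3PAuNTf2 catalytic, MeOH/H2O, rt) comes back to the route at 16.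

Step 17. Back-side attack of a weak, bulky carboxylic acid at the hindered C5 may be slow. Under forcing or more acidic conditions the C9 silyl ether oxygen could take part across the ring, or the acyl group could shift from C1 to C5. The fallback sets out from 25 and separates ring opening from ester formation. Specific-acid hydrolysis with the smallest nucleophile (0.2 M HClO4, THF/H2O, 0 °C) should open the oxirane at C5 with the same inversion to give the C1,C5-diol F4. Immediate acylation of its secondary C5 hydroxyl (3-methylbutanoic anhydride, DMAP, pyridine, CH2Cl2, 0 °C; the tertiary C1 hydroxyl does not react) comes back to the route at 27.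

Further compounds
F1 | step 9 | 2-(trimethylsilyl)cycloheptanone (silyl group on C5, either configuration; C7 isopropenyl α, C9–OSi β, C10–CH3 α) | O=C1C([Si](C)(C)C)C[C@H](C(C)=C)C[C@@H](O[Si](C)(C)C(C)(C)C)[C@@H]1C
F2 | step 9 | C1=C5 trimethylsilyl enol ether of the cycloheptanone | C[Si](C)(C)OC1=CC[C@H](C(C)=C)C[C@@H](O[Si](C)(C)C(C)(C)C)[C@@H]1C
F3 | step 10 | 1-ethynyl carbinol (C1–OH α, ethynyl β) | C#C[C@@]1(O)C=C[C@H](C(C)=C)C[C@@H](O[Si](C)(C)C(C)(C)C)[C@@H]1C
F4 | step 17 | C1,C5-diol lactone (C1–OH α, C5–OH β) | C=C1C(=O)O[C@@H]2[C@H]1C[C@@H](O[Si](C)(C)C(C)(C)C)[C@H](C)[C@@](O)(C(=O)/C=C/C)[C@H]2O
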